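## Retrosynthetic overview

1. Target ⇐ its 2,3-dione tautomer ⇐ Rubottom α-hydroxylation of a cis-fused 4(18)-methylene-3-ketone, made by Mannich methylenation of the enol silane left by a Me2CuLi conjugate addition (C-19, sets the cis ring fusion).
2. 7β-OAc ⇐ 4,6-dien-3-one (epoxidation, reductive opening) ⇐ 3-oxo-Δ4 octalone.
3. Ring A (formed second) ⇐ Mukaiyama–Michael/aldol annulation with methyl vinyl ketone at C-10 of a ring B enol silane.
4. Ring B (formed first) ⇐ organocatalytic Michael addition of propanal to methyl vinyl ketone and aldol closure, then two conjugate additions (CH3-20, then the C-11 to C-15 chain, making C-9 quaternary).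
5. Side-chain Grignard reagent ⇐ carboxylesterase desymmetrisation of dimethyl 3-methylglutarate (C-13).

Assumption: the SMILES is read as methyl (5S,7S,8S,9R,10R,13R)-7-acetoxy-2-hydroxy-3-oxocleroda-1,4(18)-dien-15-oate, a 5,10-cis-fused decalin in clerodane numbering; β means the face of H-10 (also CH3-19, the C-9 chain and the 7-oxygen), α the face of CH3-17 and CH3-20; pig liver esterase is taken to give the (R)-half-ester of 3-methylglutarate.

## Route

Step 1
Reactants: 1 propanal; 2 but-3-en-2-one (methyl vinyl ketone)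
Product: 3 (R)-2-methyl-5-oxohexanal
Conditions: (S)-2-[methoxy(diphenyl)methyl]pyrrolidine (5 mol%), ethyl 3,4-dihydroxybenzoate (20 mol%), neat, 4 °C
Reagents that add atoms: none
Why: Enamine-catalysed asymmetric Michael addition in which the anti (E)-enamine of propanal is attacked on the face away from the diarylmethyl group, setting the first ring stereocentre (later C-8) as R.

Step 2
Reactants: 3 (R)-2-methyl-5-oxohexanal
Product: 4 (R)-4-methylcyclohex-2-en-1-one
Conditions: 0.1 M aq KOH, n-Bu4NOH (cat.), Et2O–THF, reflux, short reaction time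
Reagents that add atoms: none
Why: Intramolecular aldol condensation of the methyl ketone onto the aldehyde is the only six-ring mode, and brief dilute base keeps the methyl-bearing stereocentre intact.

Step 3
Reactants: 4 (R)-4-methylcyclohex-2-en-1-one
Product: 5 trimethyl{[(3S,4R)-3,4-dimethylcyclohex-1-en-1-yl]oxy}silane
Conditions: MeMgBr, CuBr·SMe2 (5 mol%), TMSCl, HMPA, THF, −78 °C; Et3N, cold aq NaHCO3
Reagents that add atoms: methylmagnesium bromide C[Mg]Br; chlorotrimethylsilane C[Si](C)(C)Cl
Why: Copper-catalysed conjugate addition with silyl trapping adds methyl trans to the C-4 methyl and fixes the enolate as the enol silane; the new C-3 centre is removed again in step 4.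

Step 4
Reactants: 5 trimethyl{[(3S,4R)-3,4-dimethylcyclohex-1-en-1-yl]oxy}silane
Product: 6 (R)-3,4-dimethylcyclohex-2-en-1-one
Conditions: Pd(OAc)2 (1.05 equiv), MeCN, rt
Reagents that add atoms: none
Why: Saegusa–Ito oxidation: the palladium enolate loses H-3 by β-hydride elimination to give the β-methyl enone without touching the C-4 stereocentre (later C-8).

Step 5
Reactants: 7 dimethyl 3-methylpentanedioate (dimethyl 3-methylglutarate)
Product: 8 (R)-5-methoxy-3-methyl-5-oxopentanoic acid
Conditions: pig liver esterase (a carboxylesterase), phosphate buffer pH 7 with 20% MeOH, −10 °C, pH-stat (1 M NaOH); then HCl to pH 2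
Reagents that add atoms: water O
Why: Enzymatic desymmetrisation in which the esterase hydrolyses only the pro-S ester group of the prochiral diester, giving the (R)-half-ester and fixing the side-chain stereocentre (later C-13).

Step 6
Reactants: 8 (R)-5-methoxy-3-methyl-5-oxopentanoic acid
Product: 9 methyl (R)-5-hydroxy-3-methylpentanoate
Conditions: BH3·SMe2 (1.1 equiv), THF, −10 °C to rt; MeOH quench; used at once (lactonises on standing)
Reagents that add atoms: none
Why: Chemoselective borane reduction of the carboxylic acid (through the acyloxyborane) in the presence of the methyl ester, with the stereocentre not involved.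

Step 7
Reactants: 9 methyl (R)-5-hydroxy-3-methylpentanoate
Product: 10 methyl (S)-5-bromo-3-methylpentanoate
Conditions: CBr4, PPh3, CH2Cl2, 0 °C
Reagents that add atoms: tetrabromomethane BrC(Br)(Br)Br
Why: Appel bromination of the primary alcohol by SN2 at CH2; the descriptor changes to S only through the CIP priorities.

Step 8
Reactants: 10 methyl (S)-5-bromo-3-methylpentanoate
Product: 11 (S)-5-bromo-3-methylpentan-1-ol
Conditions: DIBAL-H (2.2 equiv), CH2Cl2, −78 to 0 °C; Rochelle salt
Reagents that add atoms: none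
Why: Hydride reduction of the ester to the primary alcohol, the primary bromide being inert to DIBAL-H at low temperature.

Step 9
Reactants: 11 (S)-5-bromo-3-methylpentan-1-ol
Product: 12 (S)-[(5-bromo-3-methylpentyl)oxy](tert-butyl)diphenylsilane
Conditions: TBDPSCl, imidazole, CH2Cl2, rt
Reagents that add atoms: tert-butyl(chloro)diphenylsilane CC(C)(C)[Si](Cl)(c1ccccc1)c1ccccc1
Why: Silyl ether protection so that a Grignard reagent can be formed; the TBDPS group survives TiCl4 and methoxide in steps 11 and 12.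

Step 10
Reactants: 12 (S)-[(5-bromo-3-methylpentyl)oxy](tert-butyl)diphenylsilane; 6 (R)-3,4-dimethylcyclohex-2-en-1-one
Product: 14 tert-butyl{[(3R)-5-[(1S,6R)-1,6-dimethyl-3-(trimethylsilyloxy)cyclohex-2-en-1-yl]-3-methylpentyl]oxy}diphenylsilane, via Grignard reagent 13 (not isolated)
Conditions: Mg, THF, rt; then CuBr·SMe2 (10 mol%), TMSCl, HMPA, 6, THF, −78 °C; Et3N, cold aq NaHCO3; used crude
Reagents that add atoms: chlorotrimethylsilane C[Si](C)(C)Cl
Why: Copper-catalysed conjugate addition with TMSCl trapping: the chain adds axially anti to the C-8 methyl (held pseudoaxial by allylic strain with the C-9 methyl), so it is trans to CH3-17 and CH3-20 is cis to it, and the enolate is fixed towards C-10 as the enol silane.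

Step 11
Reactants: 14 ring B enol silane (name as in step 10); 2 but-3-en-2-one
Product: 15 (3S,4R)-3-{(3R)-5-[(tert-butyldiphenylsilyl)oxy]-3-methylpentyl}-3,4-dimethyl-2-(3-oxobutyl)cyclohexan-1-one (C-2 epimers)
Conditions: TiCl4, CH2Cl2, −78 °C; aq NaHCO3
Reagents that add atoms: none
Why: Mukaiyama–Michael addition of the regiodefined enol silane puts the 3-oxobutyl chain on the hindered C-10 only; the C-10 configuration is equilibrated in step 12.

Step 12
Reactants: 15 1,5-diketone (name as in step 11)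
Product: 16 (13R)-15-[(tert-butyldiphenylsilyl)oxy]-18,19-dinorclerod-4-en-3-one (8α-CH3/9α-CH3/10β-H)
Conditions: NaOMe, MeOH, 60 °C
Reagents that add atoms: none
Why: Intramolecular aldol condensation (second stage of a Robinson annulation) closes ring A, and the epimerisable C-10 settles in the more stable 10β-H form with C-1 equatorial and only CH3-20 axial on ring B (estimated at least 4:1; the minor epimer is separated and re-equilibrated).

Step 13
Reactants: 16 silyl ether octalone (name as in step 12)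
Product: 17 (13R)-15-hydroxy-18,19-dinorclerod-4-en-3-one
Conditions: TBAF, THF, rt
Reagents that add atoms: none
Why: Fluoride cleavage of the silyl ether, driven by the Si–F bond, leaves the enone untouched.

Step 14
Reactants: 17 (13R)-15-hydroxy-18,19-dinorclerod-4-en-3-one
Product: 18 (13R)-3-oxo-18,19-dinorclerod-4-en-15-oic acid
Conditions: TEMPO (cat.), PhI(OAc)2, MeCN–H2O, rt
Reagents that add atoms: water O
Why: Oxoammonium (TEMPO) oxidation of the primary alcohol through the aldehyde hydrate to the acid, with no other oxidisable group present.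

Step 15
Reactants: 18 (13R)-3-oxo-18,19-dinorclerod-4-en-15-oic acid
Product: 19 methyl (13R)-3-oxo-18,19-dinorclerod-4-en-15-oate
Conditions: TMSCHN2, MeOH–toluene, 0 °C
Reagents that add atoms: (trimethylsilyl)diazomethane C[Si](C)(C)C=[N+]=[N-]
Why: Neutral methyl esterification with a diazoalkane installs the C-15 methyl ester without epimerising or deconjugating the enone.

Step 16
Reactants: 19 methyl (13R)-3-oxo-18,19-dinorclerod-4-en-15-oate
Product: 20 methyl (13R)-3-oxo-18,19-dinorcleroda-4,6-dien-15-oate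
Conditions: chloranil, t-BuOH, reflux
Reagents that add atoms: none
Why: Quinone dehydrogenation of the 4-en-3-one through its 3,5-dienol (hydride abstraction from C-7) gives the linear dienone and cannot go further because C-9 is quaternary.

Step 17
Reactants: 20 methyl (13R)-3-oxo-18,19-dinorcleroda-4,6-dien-15-oate
Product: 21 methyl (13R)-6β,7β-epoxy-3-oxo-18,19-dinorclerod-4-en-15-oate
Conditions: mCPBA, NaHCO3, CH2Cl2, 0 °C
Reagents that add atoms: 3-chloroperoxybenzoic acid OOC(=O)c1cccc(Cl)c1
Why: Prilezhaev epoxidation of the more electron-rich γ,δ-double bond from the β face, anti to the pseudoaxial α-CH3-20 on C-9, places the C-7 oxygen β.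

Step 18
Reactants: 21 methyl (13R)-6β,7β-epoxy-3-oxo-18,19-dinorclerod-4-en-15-oate
Product: 23 methyl (13R)-7β-hydroxy-3-oxo-18,19-dinorclerod-4-en-15-oate, via deconjugated enone 22 (not isolated)
Conditions: SmI2 (2.2 equiv), THF–MeOH, −78 °C; then Et3N (cat.), CH2Cl2, rt
Reagents that add atoms: none
Why: Single-electron reduction of the vinylogous α,β-epoxy ketone cleaves only the C-6–O bond, so the C-7–O bond keeps its β configuration, and base-catalysed isomerisation returns the double bond to conjugation.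

Step 19
Reactants: 23 methyl (13R)-7β-hydroxy-3-oxo-18,19-dinorclerod-4-en-15-oate
Product: 24 methyl (13R)-7β-acetoxy-3-oxo-18,19-dinorclerod-4-en-15-oate
Conditions: Ac2O, pyridine, DMAP (cat.), CH2Cl2, 0 °C
Reagents that add atoms: acetic anhydride CC(=O)OC(C)=O
Why: Acylation of the equatorial secondary alcohol with retention, kept cold because the 7-acyloxy enone can undergo vinylogous β-elimination with stronger base.

Step 20
Reactants: 24 methyl (13R)-7β-acetoxy-3-oxo-18,19-dinorclerod-4-en-15-oate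
Product: 25 methyl (13R)-7β-acetoxy-3-(trimethylsilyloxy)-18-nor-5β-clerod-3-en-15-oate (5β-CH3 cis to 10β-H)
Conditions: Me2CuLi (from MeLi and CuI, Et2O, 0 °C), TMSCl, THF, −78 to −30 °C; Et3N, cold aq NaHCO3; used crude
Reagents that add atoms: lithium dimethylcuprate [Li+].C[Cu-]C; chlorotrimethylsilane C[Si](C)(C)Cl
Why: Gilman conjugate addition in which methyl enters C-5 axially to ring A from the β face (syn to H-10, equatorial to ring B) because the α face is blocked by the axial CH3-20, giving the cis-fused decalin, while TMSCl traps the C-3/C-4 enolate and the ester and acetate are inert at this temperature.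

Step 21
Reactants: 25 enol silane (name as in step 20)
Product: 26 methyl (13R)-7β-acetoxy-18-(dimethylamino)-3-oxo-5β-clerodan-15-oate (C-4 epimers)
Conditions: Me2N=CH2 iodide (Eschenmoser's salt), CH2Cl2, rt; aq NaHCO3
Reagents that add atoms: N,N-dimethylmethyleneiminium iodide C=[N+](C)C.[I-]
Why: Mannich reaction of the enol silane with the preformed iminium ion (first stage of the Danishefsky α-methylenation) introduces C-18 at C-4 only, and the C-4 configuration is irrelevant.

Step 22
Reactants: 26 Mannich base (name as in step 21)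
Product: 28 methyl (13R)-7β-acetoxy-3-oxo-5β-clerod-4(18)-en-15-oate, via methiodide 27 (not isolated)
Conditions: MeI, CH2Cl2, rt; then aq NaHCO3, CH2Cl2, rt
Reagents that add atoms: none
Why: N-methylation followed by E1cB (Hofmann-type) loss of trimethylamine unveils the exocyclic α-methylene ketone under conditions that spare both esters.

Step 23
Reactants: 28 methyl (13R)-7β-acetoxy-3-oxo-5β-clerod-4(18)-en-15-oate
Product: 29 methyl (13R)-7β-acetoxy-3-(trimethylsilyloxy)-5β-cleroda-2,4(18)-dien-15-oate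
Conditions: LiHMDS (1.05 equiv), TMSCl (internal quench), THF, −78 °C; used crude
Reagents that add atoms: chlorotrimethylsilane C[Si](C)(C)Cl
Why: Kinetic enolisation with in situ silylation: C-2 carries the only enolisable hydrogens (C-4 is sp2), so the cross-conjugated 2-silyloxy diene forms regiospecifically, and the bulky amide does not add to the enone at −78 °C.

Step 24
Reactants: 29 silyloxy diene (name as in step 23)
Product: 31 methyl (13R)-7β-acetoxy-2-hydroxy-3-oxo-5β-clerod-4(18)-en-15-oate (C-2 epimers), via silyloxy epoxide 30 (not isolated)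
Conditions: dimethyldioxirane, acetone–CH2Cl2, −78 to −40 °C; then 10% aq citric acid, THF, 0 °C
Reagents that add atoms: dimethyldioxirane CC1(C)OO1
Why: Rubottom oxidation in which the dioxirane epoxidises the electron-rich enol ether double bond and not the exocyclic alkene, and hydrolysis gives the α-hydroxy ketone whose C-2 configuration is lost in step 25.

Step 25
Reactants: 31 α-hydroxy ketone (name as in step 24)
Product: 33 methyl (5S,7S,8S,9R,10R,13R)-7-acetoxy-2-hydroxy-3-oxocleroda-1,4(18)-dien-15-oate (target), via 2,3-dione 32 (not isolated)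
Conditions: Dess–Martin periodinane, NaHCO3, CH2Cl2, 0 °C to rt
Reagents that add atoms: none
Why: Dess–Martin oxidation gives the 2,3-dione, which can enolise only towards C-1 (C-4 has no hydrogen) and so tautomerises to the diosphenol of the target.

## Compound list

1 | propanal | CCC=O | starting material
2 | but-3-en-2-one (methyl vinyl ketone) | CC(=O)C=C | starting material
3 | (R)-2-methyl-5-oxohexanal | O=C[C@H](C)CCC(C)=O | intermediate
4 | (R)-4-methylcyclohex-2-en-1-one | O=C1C=C[C@H](C)CC1 | intermediate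
5 | trimethyl{[(3S,4R)-3,4-dimethylcyclohex-1-en-1-yl]oxy}silane | C[Si](C)(C)OC1=C[C@@H](C)[C@H](C)CC1 | intermediate
6 | (R)-3,4-dimethylcyclohex-2-en-1-one | O=C1C=C(C)[C@H](C)CC1 | intermediate
7 | dimethyl 3-methylpentanedioate | COC(=O)CC(C)CC(=O)OC | starting material
8 | (R)-5-methoxy-3-methyl-5-oxopentanoic acid | OC(=O)C[C@@H](C)CC(=O)OC | intermediate
9 | methyl (R)-5-hydroxy-3-methylpentanoate | OCC[C@@H](C)CC(=O)OC | intermediate
10 | methyl (S)-5-bromo-3-methylpentanoate | BrCC[C@@H](C)CC(=O)OC | intermediate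
11 | (S)-5-bromo-3-methylpentan-1-ol | BrCC[C@@H](C)CCO | intermediate
12 | (S)-[(5-bromo-3-methylpentyl)oxy](tert-butyl)diphenylsilane | BrCC[C@@H](C)CCO[Si](c1ccccc1)(c1ccccc1)C(C)(C)C | intermediate
13 | (S)-{5-[(tert-butyldiphenylsilyl)oxy]-3-methylpentyl}magnesium bromide (Grignard reagent, not isolated) | Br[Mg]CC[C@@H](C)CCO[Si](c1ccccc1)(c1ccccc1)C(C)(C)C | intermediate
14 | tert-butyl{[(3R)-5-[(1S,6R)-1,6-dimethyl-3-(trimethylsilyloxy)cyclohex-2-en-1-yl]-3-methylpentyl]oxy}diphenylsilane | C[Si](C)(C)OC1=C[C@@](C)(CC[C@@H](C)CCO[Si](c2ccccc2)(c2ccccc2)C(C)(C)C)[C@H](C)CC1 | intermediate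
15 | (3S,4R)-3-{(3R)-5-[(tert-butyldiphenylsilyl)oxy]-3-methylpentyl}-3,4-dimethyl-2-(3-oxobutyl)cyclohexan-1-one, C-2 epimers | CC(=O)CCC1[C@@](C)(CC[C@@H](C)CCO[Si](c2ccccc2)(c2ccccc2)C(C)(C)C)[C@H](C)CCC1=O | intermediate
16 | (13R)-15-[(tert-butyldiphenylsilyl)oxy]-18,19-dinorclerod-4-en-3-one (8α-CH3, 9α-CH3, 10β-H) | O=C1CC[C@@H]2[C@@](C)(CC[C@@H](C)CCO[Si](c3ccccc3)(c3ccccc3)C(C)(C)C)[C@H](C)CCC2=C1 | intermediate
17 | (13R)-15-hydroxy-18,19-dinorclerod-4-en-3-one | O=C1CC[C@@H]2[C@@](C)(CC[C@@H](C)CCO)[C@H](C)CCC2=C1 | intermediate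
18 | (13R)-3-oxo-18,19-dinorclerod-4-en-15-oic acid | O=C1CC[C@@H]2[C@@](C)(CC[C@@H](C)CC(=O)O)[C@H](C)CCC2=C1 | intermediate
19 | methyl (13R)-3-oxo-18,19-dinorclerod-4-en-15-oate | O=C1CC[C@@H]2[C@@](C)(CC[C@@H](C)CC(=O)OC)[C@H](C)CCC2=C1 | intermediate
20 | methyl (13R)-3-oxo-18,19-dinorcleroda-4,6-dien-15-oate | O=C1CC[C@@H]2[C@@](C)(CC[C@@H](C)CC(=O)OC)[C@H](C)C=CC2=C1 | intermediate
21 | methyl (13R)-6β,7β-epoxy-3-oxo-18,19-dinorclerod-4-en-15-oate | O=C1CC[C@@H]2[C@@](C)(CC[C@@H](C)CC(=O)OC)[C@H](C)[C@H]3O[C@H]3C2=C1 | intermediate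
22 | methyl (13R)-7β-hydroxy-3-oxo-18,19-dinorclerod-5-en-15-oate (not isolated) | O=C1CC[C@@H]2[C@@](C)(CC[C@@H](C)CC(=O)OC)[C@H](C)[C@@H](O)C=C2C1 | intermediate
23 | methyl (13R)-7β-hydroxy-3-oxo-18,19-dinorclerod-4-en-15-oate | O=C1CC[C@@H]2[C@@](C)(CC[C@@H](C)CC(=O)OC)[C@H](C)[C@@H](O)CC2=C1 | intermediate
24 | methyl (13R)-7β-acetoxy-3-oxo-18,19-dinorclerod-4-en-15-oate | O=C1CC[C@@H]2[C@@](C)(CC[C@@H](C)CC(=O)OC)[C@H](C)[C@@H](OC(C)=O)CC2=C1 | intermediate
25 | methyl (13R)-7β-acetoxy-3-(trimethylsilyloxy)-18-nor-5β-clerod-3-en-15-oate (cis-fused, 5β-CH3) | C1=C(O[Si](C)(C)C)CC[C@@H]2[C@@](C)(CC[C@@H](C)CC(=O)OC)[C@H](C)[C@@H](OC(C)=O)C[C@]12C | intermediate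
26 | methyl (13R)-7β-acetoxy-18-(dimethylamino)-3-oxo-5β-clerodan-15-oate, C-4 epimers | CN(C)CC1C(=O)CC[C@@H]2[C@@](C)(CC[C@@H](C)CC(=O)OC)[C@H](C)[C@@H](OC(C)=O)C[C@]12C | intermediate
27 | 18-(trimethylammonio) iodide of 26 (not isolated) | C[N+](C)(C)CC1C(=O)CC[C@@H]2[C@@](C)(CC[C@@H](C)CC(=O)OC)[C@H](C)[C@@H](OC(C)=O)C[C@]12C.[I-] | intermediate
28 | methyl (13R)-7β-acetoxy-3-oxo-5β-clerod-4(18)-en-15-oate | C=C1C(=O)CC[C@@H]2[C@@](C)(CC[C@@H](C)CC(=O)OC)[C@H](C)[C@@H](OC(C)=O)C[C@]12C | intermediate
29 | methyl (13R)-7β-acetoxy-3-(trimethylsilyloxy)-5β-cleroda-2,4(18)-dien-15-oate | C=C1C(O[Si](C)(C)C)=CC[C@@H]2[C@@](C)(CC[C@@H](C)CC(=O)OC)[C@H](C)[C@@H](OC(C)=O)C[C@]12C | intermediate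
30 | methyl (13R)-7β-acetoxy-2,3-epoxy-3-(trimethylsilyloxy)-5β-clerod-4(18)-en-15-oate (not isolated) | C=C1C3(O[Si](C)(C)C)OC3C[C@@H]2[C@@](C)(CC[C@@H](C)CC(=O)OC)[C@H](C)[C@@H](OC(C)=O)C[C@]12C | intermediate
31 | methyl (13R)-7β-acetoxy-2-hydroxy-3-oxo-5β-clerod-4(18)-en-15-oate, C-2 epimers | C=C1C(=O)C(O)C[C@@H]2[C@@](C)(CC[C@@H](C)CC(=O)OC)[C@H](C)[C@@H](OC(C)=O)C[C@]12C | intermediate
32 | methyl (13R)-7β-acetoxy-2,3-dioxo-5β-clerod-4(18)-en-15-oate (not isolated) | C=C1C(=O)C(=O)C[C@@H]2[C@@](C)(CC[C@@H](C)CC(=O)OC)[C@H](C)[C@@H](OC(C)=O)C[C@]12C | intermediate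
33 | methyl (5S,7S,8S,9R,10R,13R)-7-acetoxy-2-hydroxy-3-oxocleroda-1,4(18)-dien-15-oate | C=C1C(=O)C(O)=C[C@@H]2[C@@](C)(CC[C@@H](C)CC(=O)OC)[C@H](C)[C@@H](OC(C)=O)C[C@]12C | target

## Step count and risks

Total steps: 25. Longest linear sequence: 21 (steps 5 to 9, then 10 to 25); the ring B branch (steps 1 to 4) joins at step 10.

Most likely to fail:

Step 18 (reductive opening of the vinylogous epoxy ketone). The samarium dienolate may expel the 7-oxygen and return dienone 20, or the product may be over-reduced. The fallback sets out from dienone 20 and avoids the epoxide altogether. CuCl/NaOt-Bu/Xantphos-catalysed 1,6-conjugate borylation with B2pin2 (MeOH, THF, rt) puts boron on C-7 anti to the axial CH3-20 and gives methyl (13R)-7β-(4,4,5,5-tetramethyl-1,3,2-dioxaborolan-2-yl)-3-oxo-18,19-dinorclerod-4-en-15-oate F1. Oxidation with NaBO3·4H2O (THF–H2O) converts C–B into C–OH with retention, and the route is rejoined at compound 23.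

Step 20 (cuprate addition to the hindered β,β-disubstituted enone). The addition may be slow, may give some trans-fused product, or may attack the acetate. The fallback sets out from enone 24 and delivers the angular methyl as a cyclopropane carbon.
- Luche reduction (NaBH4, CeCl3·7H2O, MeOH, −78 °C) by axial hydride attack gives methyl (13R)-7β-acetoxy-3β-hydroxy-18,19-dinorclerod-4-en-15-oate F2.
- Hydroxyl-directed Furukawa–Simmons–Smith cyclopropanation (Et2Zn, CH2I2, CH2Cl2, 0 °C) on the β face gives methyl (13R)-7β-acetoxy-3β-hydroxy-4β,5β-methano-18,19-dinorclerodan-15-oate F3.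
- Dess–Martin oxidation gives methyl (13R)-7β-acetoxy-4β,5β-methano-3-oxo-18,19-dinorclerodan-15-oate F4.
- SmI2/HMPA/t-BuOH (THF, −78 °C) cleaves the exocyclic cyclopropane bond, the one that overlaps with the carbonyl π system, turning the methano carbon into CH3-19 and leaving the samarium enolate methyl (13R)-7β-acetoxy-3-(diiodosamariooxy)-18-nor-5β-clerod-3-en-15-oate F5.
- Silylation in the flask (TMSCl, Et3N) rejoins the route at compound 25.

Step 23 (silyl dienol ether of the α-methylene ketone, and the Rubottom sequence that depends on it). The enone is a Michael acceptor and can oligomerise or add the base. The fallback sets out from enone 28 and uses a direct Riley oxidation (SeO2, dioxane–H2O, 80 °C). The only enolisable α-methylene (C-2) is oxidised to the 2,3-dione 32, which tautomerises to the target, so the route is rejoined at compound 33 without passing through 29 to 31. This fallback makes no new compound (none F0).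

Further compounds
F1 | step 18 | methyl (13R)-7β-(4,4,5,5-tetramethyl-1,3,2-dioxaborolan-2-yl)-3-oxo-18,19-dinorclerod-4-en-15-oate | O=C1CC[C@@H]2[C@@](C)(CC[C@@H](C)CC(=O)OC)[C@H](C)[C@@H](B3OC(C)(C)C(C)(C)O3)CC2=C1
F2 | step 20 | methyl (13R)-7β-acetoxy-3β-hydroxy-18,19-dinorclerod-4-en-15-oate | O[C@H]1CC[C@@H]2[C@@](C)(CC[C@@H](C)CC(=O)OC)[C@H](C)[C@@H](OC(C)=O)CC2=C1
F3 | step 20 | methyl (13R)-7β-acetoxy-3β-hydroxy-4β,5β-methano-18,19-dinorclerodan-15-oate | O[C@H]1CC[C@@H]2[C@@](C)(CC[C@@H](C)CC(=O)OC)[C@H](C)[C@@H](OC(C)=O)C[C@@]23C[C@@H]13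
F4 | step 20 | methyl (13R)-7β-acetoxy-4β,5β-methano-3-oxo-18,19-dinorclerodan-15-oate | O=C1CC[C@@H]2[C@@](C)(CC[C@@H](C)CC(=O)OC)[C@H](C)[C@@H](OC(C)=O)C[C@@]23C[C@@H]13
F5 | step 20 | methyl (13R)-7β-acetoxy-3-(diiodosamariooxy)-18-nor-5β-clerod-3-en-15-oate | C1=C(O[Sm](I)I)CC[C@@H]2[C@@](C)(CC[C@@H](C)CC(=O)OC)[C@H](C)[C@@H](OC(C)=O)C[C@]12C
F0 | step 23 | none | none
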